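The vessel is a stirred slurry at constant temperature. The solid substrate enters solution as starting material, and we take the target to form from that dissolved material.

in all of them: solid substrate 1.5 M; free catalyst 2.1 mM
- zeta: second substrate 1.5 M; the very flask that is asked about, followed so far
- flask: second substrate 1.50 M; time 12 min

zeta run (percent of the solid substrate charged)

| time / s | target / % | starting material / % |
|---|---|---|
| 10.0 | 0.1 | 1.2 |
| 15.0 | 0.6 | 1.8 |
| 40.0 | 0.3 | 4.2 |
| 80.0 | 0 | 8.4 |

(readings scatter by 0.3 percentage points)

- solid substrate is a solid; its amount is given per volume of the solution
- at the start none of the solid substrate is in solution
- starting material means what is dissolved; the solid is not counted in it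
- starting material is what solid substrate becomes in solution

- north-west: doubling the solubility of the solid substrate, all else as stated
- north: doubling the dissolution coefficient of the solid substrate, all else as stated
- south-east: doubling the amount of free catalyst, all else as stated

- amount of target at 12 min, in percent of the solid substrate charged
- concentration of starting material in solution at 80 s, in percent of saturation
- the change that raises the amount of target at 12 min, in percent of the solid substrate charged most ("none" if none brings more than 2 percentage points) (north-west / north / south-east / none)
- amount of target at 12 min, in percent of the solid substrate charged, after north-west

The concentration we watch is the dissolved starting material, and we take the rate to target as first order in it. In the zeta flask its readings keep to a line, reaching 8.4 % of the charge at 80.0 s, which looks like a zero-order feed. So we carry the feed time, the time the whole charge would need to enter solution at this opening pace: 15.9 min. On that line the dissolved share at 12 min is 75.6 %.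

With that first-order step, a share rising linearly makes target rise with the square of time. Fitting the four target readings to that square and running it to 12 min gives 7.43 %, a reading whose scatter is 24 percentage points.

The forecast says 4 % of target, 12 % of saturation at 80 s, south-east as the best change, and 7 % after north-west. Its ground: “Starting material accumulates unconsumed, so the catalytic step is limiting, not dissolution”.

Our weak link is the straight line, so we now let dissolution slow as the solution fills. Taking the forecast's saturation share and an exponential approach, 1.15 is the elapsed time in units of the approach time. The time-summed dissolved share then shrinks by the factor 0.706, and our own figure becomes 5.25 % of target, above the forecast's 4 %.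

The flask gives 5.82 % of target, south-east as the best change with a gain of 7.1 points, and 10.5 % after north-west. Its starting material stands at 12.0 % of saturation at 80 s.

    starting material + free catalyst ⇌ catalyst intermediate A (K = 0.490 /M, k = 58.4 /M/min)
    second substrate + free catalyst ⇌ catalyst intermediate B (K = 2.10 /M, k = 91.0 /M/min)
    catalyst intermediate A → free catalyst + target (k = 43.1 /min)
    solid substrate ⇌ starting material, rate k4*(cs4 - [starting material]) while solid is left; crystals form when [starting material] > cs4 (solubility = 1.10 M, k = 0.0967 /min)
    catalyst intermediate B → free catalyst + second product (k = 77.6 /min)

In the flask 47.8 % of the charge is still solid at 12.0 min, so 52.2 % has dissolved, less than the straight line's 75.6 %. With 0.38 M of solid substrate in the neighbouring flask, the feed time shrinks with the charge to 4.02 min, shorter than 12 min, so its solid should be gone by then. It stands at 0 %, and that neighbouring flask holds 16.0 % of target.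

(The readings stem from a simulated flask with constants of no real substance, noise included.)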